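Oak and cedar hold the same charge and differ in time, so I follow one substrate molecule at its forks: flipped by the racemization catalyst, or taken by the free catalyst, which takes left-handed substrate faster than right-handed, as Saturday's last reading shows with 21.9% against 41.1%.

common to all: left-handed substrate 0.020 M; right-handed substrate 0.020 M; free catalyst 5 mol%; racemization catalyst 0.5 mol%

| run | reagent | added ligand | remark | time |
|---|---|---|---|---|
| Saturday's | 4 equiv | 1.7 mM | run made earlier |  |
| Tuesday's | 4 equiv | 2.6 mM | run made earlier |  |
| oak | 4.00 equiv | 1.2 mM |  | 6.0 d |
| cedar | 4.00 equiv | 1.2 mM |  | 1.5 d |

- Saturday's (time / d: right-handed substrate / %, left-handed substrate / %, left-handed product / %): 0.500: 46.8, 46.2, 5.8; 1.04: 44.9, 41.5, 12.7; 1.67: 42.9, 34.9, 18.4; 2.08: 43.3, 33.4, 20.8; 2.50: 42.3, 30.2, 23.8; 3.00: 42.9, 26.7, 27.0; 4.00: 41.1, 21.9, 32.1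
- Tuesday's (time / d: right-handed substrate / %, left-handed substrate / %, left-handed product / %): 0.208: 49.3, 50.1, 1.6; 0.500: 48.1, 47.6, 4.2; 1.04: 47.1, 43.5, 8.9; 1.67: 46.1, 40.9, 12.0; 2.00: 45.1, 38.5, 14.1; 3.00: 44.3, 32.9, 19.8; 4.00: 43.9, 28.5, 24.2

(each reading ± 0.5 percentage points)

- free catalyst is single-handed; left-handed substrate and right-handed substrate are mirror images of each other, charged as a racemate, each of them at the stated concentration
- candidate steps: reagent + free catalyst + left-handed substrate -> free catalyst + left-handed product; reagent + free catalyst + right-handed substrate -> free catalyst + right-handed product; left-handed substrate + racemization catalyst <-> right-handed substrate + racemization catalyst; free catalyst + added ligand <-> idle complex; racemization catalyst -> spent catalyst; reagent -> decomposition product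
- an excess is the difference of the two amounts in percent of their sum
- an excess is below zero if the other one leads

* the flask that ends with the higher excess of right-handed substrate over left-handed substrate among what is left of the two, or "neither" when 2 percentage points or less lies between them (oak / cedar / neither)
* excess of right-handed substrate over left-handed substrate among what is left of the two at the end, oak
* excess of right-handed substrate over left-handed substrate among what is left of the two at the end, cedar

Once flipping fades, this is a kinetic resolution: x = ln([right-handed substrate]/[left-handed substrate]) climbs each day by a left-handed molecule's daily chance of being taken minus a right-handed one's. I call that the parting rate. Then x is the parting rate times the time less a delay, and the excess is tanh(x/2). Between 1.67 d and 4.00 d the readings give 0.182 d⁻¹ in Saturday's run and 0.134 d⁻¹ in Tuesday's; run back to zero, those lines put the delay at 0.534 d and 0.777 d.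

Which must be good? The spread of the delays is 25.2% of cedar's time beyond the shorter delay but 4.46% of oak's, so cedar feels it more than oak does. The parting rate enters both flasks in proportion, and it must be extrapolated. The selectivity needs no value of its own, since it sits inside that rate.

If ligand holds free catalyst as idle complex, the reciprocal rate rises roughly in line with ligand. At 1.2 mM the parting rate, the daily rise of x, is then 0.226 d⁻¹. With the mean delay 0.655 d, I reckon 54.0% for oak and 9.52% for cedar, a gap far above the margin of 2 percentage points.

The forecast, for a flask “whose racemization catalyst dies early”, names oak with 53% and 9.5%, its oak figure lower than mine.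

The flasks give oak, with 57.7% in oak and 10.7% in cedar.

    reagent + free catalyst + left-handed substrate → free catalyst + left-handed product (k = 7.70 M⁻² min⁻¹)
    reagent + free catalyst + right-handed substrate → free catalyst + right-handed product (k = 0.880 M⁻² min⁻¹)
    left-handed substrate + racemization catalyst ⇌ right-handed substrate + racemization catalyst, rate k3*[racemization catalyst]*[left-handed substrate] forward; the back reaction follows from the equilibrium constant (k = 75.0 M⁻¹ min⁻¹)
    free catalyst + added ligand ⇌ idle complex, settled at all times (K = 2400 M⁻¹)
    racemization catalyst → spent catalyst (k = 0.00210 min⁻¹)
    reagent → decomposition product (k = 1.60 × 10⁻⁶ min⁻¹)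

In cedar the forward half-life of left-handed substrate by racemization is 0.47 d at 0.656 d, while the two-way relaxation half-life has reached 2.99 d at 1.50 d. Cedar's racemization catalyst then stands at 1.07% of its charge. From cedar's end to oak's, x climbs by 0.245 d⁻¹, beside my 0.226 d⁻¹. A neighbouring flask, cedar with 8.5 mol% of free catalyst, keeps 52.0% of it free against cedar's 40.7%, so my rate scales to 0.491 d⁻¹ and with my delay gives 20.5%; that flask stands at 21.0%.

(The runs stem from a simulated flask from invented constants.)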